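Numbering used throughout: the carbon chain of the target is numbered from the amide-bearing CH2 (C1) to the terminal methyl (C30). Ring A is the oxane O/C12–C16, ring B the oxane O/C18–C22. Compound numbers 1–40 are those of the steps.

## The problem

The target 40 is a C30 chain with an N-(2-methoxyacryloyl)amino group on C1, a free hydroxyl on C2, a primary carbamate on C4, an E,E-diene C6–C9 (methyl on C7), ring A, a CH2 link (C17), ring B with a 20-OMe, and an all-E triene C24–C29 (methyl on C25). It has eleven stereocentres: 2S,4R (an anti-1,3 pair), 10R, 12S,13R,15S,16R on ring A, 18S,20S,22R on ring B, and 23S. Ring A is 2,6-cis with an equatorial 15-methyl and a tertiary C13 alcohol whose methyl is axial; these four centres sit on one ring, so one of them can control the others. Ring B is all-cis 2,4,6 and its C22 is anti to exocyclic C23, so the C22/C23 pair can control C18 and C20. C10 and the C2/C4 pair are isolated from the rest and must be bought or set by a reagent. The triene and diene do not survive acid or hydrogenation, the 2-methoxyacrylamide is an enol ether, the carbamate sits next to a free hydroxyl and the C13 alcohol is tertiary, so nothing at the end may need acid or strong base. The feature that makes the key step possible is in ring A: the ring oxygen is on C12, the next ring carbon C13 also bears oxygen, and C13–C14–C15–C16 are four contiguous ring carbons ending at the second O-bearing carbon. This is a (furan-2-yl)carbinol (C12 the carbinol carbon, C13–C16 the furan C2–C5) after oxidative ring expansion, which leaves a C13 ketone and a C14=C15 alkene exactly where the two methyl groups must go.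

## Retrosynthesis

**C7–C8 (final union).** Target 40 is cut between the two sp2 carbons C7 and C8 into vinyl iodide 32 (C8–C30) and alkenylboronate 39 (C1–C7). Cutting C8=C9 by olefination would leave the diene geometry to a late, hard-to-separate E/Z outcome, and cutting C5–C6 would need an sp3–sp2 coupling next to the oxygenated C4. The cut separates two stereocentres and all nitrogen functionality from the nine-stereocentre core. The forward reaction must retain both alkene geometries and tolerate free hydroxyls, carbamate, amide, enol ether and triene.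

**West fragment 39.** Boronate 39 goes back through amino alcohol 38, epoxy boronate 37, carbamate 36 and epoxy alcohol 34 to the C2-symmetric diepoxide 33. The bonds cut are N–C(O), C1–N, C6=C7 (cross-metathesis), O–C(O) of the carbamate and C5–C6 (epoxide opening by vinyl). Both stereocentres are bought in one building block, and the two hydroxyls are told apart by the order in which the two epoxides are opened, so no protecting group is needed. The forward reactions must give mono-opening of 33 and the C6=C7 geometry with boron trans to the chain.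

**Polyene termini of 32.** Vinyl iodide 32 comes from aldehyde 31 (C8=C9 by Takai olefination), which comes from alcohol 30 and silyl ether 29. The triene of 29 is cut at C27–C28 (Suzuki, dienyl iodide 28), C26=C27 (Takai, enal 27) and C24=C25 (Wittig, aldehyde 26 from alcohol 25 and benzyl ether 24). Building the triene stepwise after ring B is chosen over carrying it through, because ring B is closed in acid. Each step must be E-selective and must not epimerise C23 or C10.

**Ring B (fragment union).** Methyl ether 24 comes from alcohol 23, which is cut by a Prins disconnection (O–C18, C18–C19, C20–O) into aldehyde 17 and homoallylic alcohol 21, via trifluoroacetate 22. Cutting O–C22 instead (oxa-Michael) would cost three more steps after the union, and reversing the roles would put the epimerisable C23 next to the aldehyde. The cut halves the core and makes C18 and C20 from C22 in the coupling event. The forward reaction needs a chair transition state with both flanking groups equatorial and acid-stable protecting groups (TBDPS, benzyl).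

**East alcohol 21.** Alcohol 21 comes from aldehyde 20 by chelation-controlled allylation (C21–C22), and 20 from benzyl ether 19 and the Roche ester 18, which supplies C23. The anti C22/C23 relation is the chelation outcome, so no chiral reagent is needed.

**Ring A substituents.** Aldehyde 17 comes from alcohol 16 and benzyl ether 15. The C13–CH3 bond of 15 is cut back to ketone 14, and the C15–CH3 bond of 14 back to enone 13. Both additions are controlled by the ring (C15 by C16, C13 by the chair), so they need no reagent control. The precursor 13 has only C10, C12 and C16 set.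

**Ring A core (key step).** Enone 13 is cut at O12–C16 and C16–H and traced through hemiketal 12 to furyl carbinol 11. Against the neighbouring cuts (oxa-Michael at O–C16, epoxide opening at O–C12), this one turns a flat, achiral furan into the ring, sets C16 from C12, and leaves the C13 carbonyl and the C14=C15 alkene for the next two centres. The forward reaction must oxidise only the furan and must reduce the hemiketal carbon cis to H-12.

**Furyl carbinol 11.** C12 is set by asymmetric transfer hydrogenation of ketone 10. Ketone 10 is cut at C11–C12 into Weinreb amide 6 and bromide 8 (via Grignard reagent 9). Amide 6 comes from furan 1 through 2, 3, 4 and 5, and bromide 8 from the commercial bromo alcohol 7, which carries C10.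

## Roads not taken

**Alternative 1:** the most obvious plan cuts O–C16 of ring A as an oxa-Michael bond. A linear C9–C18 chain, dihydroxy enoate A1, made by asymmetric dihydroxylation of a C12=C13 trisubstituted alkene, would be cyclised with base to the ring-A ester A2. This needs C10, C15 and the C12/C13 diol each set by its own reagent-controlled step on an acyclic chain of about ten steps. In A1 the tertiary C13 hydroxyl can also add to C16 (5-exo, giving an oxolane), and the 2,6-cis ring comes only from thermodynamic equilibration. The furan route sets one centre by catalysis, relays three from it, and has only one hydroxyl that can close the ring.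

**Alternative 2:** cut O–C12 as an epoxide opening. Epoxy alcohol A3 (C12/C13 epoxide, C16 hydroxyl) would close 6-endo at C12 with inversion and leave the C13 tertiary alcohol. The epoxide is trisubstituted with the tertiary carbon at C13 and no π-group on C12, so acid-promoted opening is biased to C13 (5-exo, oxolane). A3 also needs a geometrically pure trisubstituted alkene, an asymmetric epoxidation and separate control of C15 and C16. The chosen plan has no regiochemical question in the ring closure.

**Alternative 3:** close ring B without a Prins reaction, by Horner–Wadsworth–Emmons union of aldehyde 17 with β-ketophosphonate A4, then desilylation and 6-endo oxa-Michael closure to oxan-4-one A5, followed by reduction and methylation. This avoids acid but needs three operations after the union to reach alcohol 23, sets C18 only by equilibration and C20 by a separate hydride step, and A4 is several steps longer than alcohol 21. The Prins union sets both centres and delivers the C20 oxygen in one event.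

Key step: step 7

Remark: the C2-symmetric diepoxide 33 is taken as a purchasable chiral building block.

## Steps

Step 1
Reactants: 1 furan
Product: 3 2-(furan-2-yl)ethanol, via 2-furyllithium 2 (not isolated)
Conditions: n-BuLi, THF, −78 to 0 °C; then oxirane, 0 °C to rt
Reagents that add atoms: oxirane C1CO1
Why: Furan is lithiated at C2 and the furyllithium opens oxirane (SN2), which installs the future C17–C18 unit; standard α-lithiation and epoxide alkylation of furan.

Step 2
Reactants: 3 2-(furan-2-yl)ethanol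
Product: 4 2-[2-(benzyloxy)ethyl]furan
Conditions: NaH, BnBr, Bu4NI (cat.), THF, 0 °C to rt
Reagents that add atoms: benzyl bromide BrCc1ccccc1
Why: Williamson etherification; benzyl survives the later TFA/Et3SiH and organometallic steps and can be removed by hydrogenolysis while the molecule still has no alkene.

Step 3
Reactants: 4 2-[2-(benzyloxy)ethyl]furan
Product: 6 5-[2-(benzyloxy)ethyl]-N-methoxy-N-methylfuran-2-carboxamide, via 5-lithiofuran 5 (not isolated)
Conditions: n-BuLi, THF, −78 to −10 °C; then ClC(O)N(OMe)Me, −78 °C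
Reagents that add atoms: N-methoxy-N-methylcarbamoyl chloride CON(C)C(Cl)=O
Why: The free α-position of the 2-alkylfuran is lithiated and acylated by the carbamoyl chloride, giving the Weinreb amide (future C12) in one operation.

Step 4
Reactants: 7 (S)-3-bromo-2-methylpropan-1-ol
Product: 8 (S)-(3-bromo-2-methylpropoxy)(tert-butyl)diphenylsilane
Conditions: TBDPSCl, imidazole, CH2Cl2, rt
Reagents that add atoms: tert-butyl(chloro)diphenylsilane CC(C)(C)[Si](Cl)(c1ccccc1)c1ccccc1
Why: Silylation of the primary alcohol of the chiral-pool unit that supplies C9–C11 with C10 already set; TBDPS resists TFA, Grignard reagents and hydrogenolysis and stays until step 22.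

Step 5
Reactants: 8 (S)-(3-bromo-2-methylpropoxy)(tert-butyl)diphenylsilane; 6 5-[2-(benzyloxy)ethyl]-N-methoxy-N-methylfuran-2-carboxamide
Product: 10 (3R)-1-{5-[2-(benzyloxy)ethyl]furan-2-yl}-4-(tert-butyldiphenylsilyloxy)-3-methylbutan-1-one, via Grignard reagent 9 (not isolated)
Conditions: Mg, I2 (cat.), THF, reflux; then 6, THF, 0 °C
Reagents that add atoms: none
Why: Weinreb ketone synthesis: the Grignard reagent adds once to the amide because the chelated tetrahedral intermediate is stable until work-up; this forms C11–C12.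

Step 6
Reactants: 10 (3R)-1-{5-[2-(benzyloxy)ethyl]furan-2-yl}-4-(tert-butyldiphenylsilyloxy)-3-methylbutan-1-one
Product: 11 (1S,3R)-1-{5-[2-(benzyloxy)ethyl]furan-2-yl}-4-(tert-butyldiphenylsilyloxy)-3-methylbutan-1-ol
Conditions: RuCl[(S,S)-TsDPEN](p-cymene) (1 mol %), HCO2H/Et3N 5:2, rt
Reagents that add atoms: none
Why: Noyori asymmetric transfer hydrogenation of an alkyl 2-furyl ketone; with the furan in the aryl position of the transition state the (S,S) catalyst gives the S carbinol, so C12 is set by the catalyst and not by remote C10.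

Step 7
Reactants: 11 (1S,3R)-1-{5-[2-(benzyloxy)ethyl]furan-2-yl}-4-(tert-butyldiphenylsilyloxy)-3-methylbutan-1-ol
Product: 13 (2S,6R)-6-[2-(benzyloxy)ethyl]-2-[(2R)-3-(tert-butyldiphenylsilyloxy)-2-methylpropyl]-2H-pyran-3(6H)-one (2,6-cis; chain numbering 10R,12S,16R), via Achmatowicz hemiketal 12 (not isolated)
Conditions: NBS, NaHCO3, THF/H2O 4:1, 0 °C; then Et3SiH, TFA, CH2Cl2, −40 to −20 °C
Reagents that add atoms: water O
Why: NBS transfers bromonium to the electron-rich 2,5-dialkylfuran, water adds, and the resulting 2,5-dihydrofuran opens to the Z-ene-1,4-dione, whose C12 hydroxyl adds to the C16 ketone to give hemiketal 12 (Achmatowicz rearrangement). TFA then ionises 12 to a cyclic oxocarbenium ion, which Et3SiH reduces at C16. The closest known reaction type is the Achmatowicz rearrangement followed by ionic hemiketal reduction, as used for cis-2,6-disubstituted dihydropyranones. Ring A is closed by O12–C16 bond formation, a 6-exo-trig addition of the hydroxyl to the ketone. The only new stereocentre, C16, is controlled by C12: hydride adds along the axial trajectory to the half-chair oxocarbenium ion with the C12 side chain pseudoequatorial, so H-16 ends cis to H-12. C12 is α to the new ketone but the cis isomer is also the thermodynamic one, so adventitious enolisation does not erode it. The step needs oxidation of the furan in preference to the benzyl and phenyl rings, which the far higher nucleophilicity of the furan secures, and hydride capture at C16 in preference to 1,4-reduction of the enone, which the greater electrophilicity of the oxocarbenium carbon secures.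

Step 8
Reactants: 13 (2S,6R)-6-[2-(benzyloxy)ethyl]-2-[(2R)-3-(tert-butyldiphenylsilyloxy)-2-methylpropyl]-2H-pyran-3(6H)-one
Product: 14 (2S,5S,6R)-6-[2-(benzyloxy)ethyl]-2-[(2R)-3-(tert-butyldiphenylsilyloxy)-2-methylpropyl]-5-methyloxan-3-one
Conditions: Me2CuLi (from MeLi and CuI), Et2O, −78 °C
Reagents that add atoms: lithium dimethylcuprate [Li+].C[Cu-]C
Why: Conjugate addition of the Gilman cuprate to the cyclic enone; methyl enters C15 anti to the adjacent C16 side chain (and to the cis C12 side chain), giving the 15,16-trans, all-equatorial ketone.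

Step 9
Reactants: 14 (2S,5S,6R)-6-[2-(benzyloxy)ethyl]-2-[(2R)-3-(tert-butyldiphenylsilyloxy)-2-methylpropyl]-5-methyloxan-3-one
Product: 15 (2S,3R,5S,6R)-6-[2-(benzyloxy)ethyl]-2-[(2R)-3-(tert-butyldiphenylsilyloxy)-2-methylpropyl]-3,5-dimethyloxan-3-ol
Conditions: MeMgBr, toluene/Et2O, −78 °C
Reagents that add atoms: methylmagnesium bromide C[Mg]Br
Why: Grignard addition to the oxan-3-one from the axial direction, which is open because one 1,3-diaxial partner is the ring oxygen and the other only H-15 (the same preference that gives axial angular methyls in ladder-polyether carbinols); this places methyl axial and hydroxyl equatorial at C13.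

Step 10
Reactants: 15 (2S,3R,5S,6R)-6-[2-(benzyloxy)ethyl]-2-[(2R)-3-(tert-butyldiphenylsilyloxy)-2-methylpropyl]-3,5-dimethyloxan-3-ol
Product: 16 (2S,3R,5S,6R)-2-[(2R)-3-(tert-butyldiphenylsilyloxy)-2-methylpropyl]-6-(2-hydroxyethyl)-3,5-dimethyloxan-3-ol
Conditions: H2 (1 atm), Pd(OH)2/C, EtOAc/EtOH, rt
Reagents that add atoms: none
Why: Hydrogenolysis of the benzyl ether; no alkene is present and the silyl ether and tertiary alcohol are inert.

Step 11
Reactants: 16 (2S,3R,5S,6R)-2-[(2R)-3-(tert-butyldiphenylsilyloxy)-2-methylpropyl]-6-(2-hydroxyethyl)-3,5-dimethyloxan-3-ol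
Product: 17 2-{(2R,3S,5R,6S)-6-[(2R)-3-(tert-butyldiphenylsilyloxy)-2-methylpropyl]-5-hydroxy-3,5-dimethyloxan-2-yl}acetaldehyde
Conditions: Dess–Martin periodinane, NaHCO3, CH2Cl2, 0 °C to rt
Reagents that add atoms: none
Why: Dess–Martin oxidation of the primary alcohol to the C18 aldehyde; the tertiary alcohol cannot be oxidised and the buffer suppresses β-elimination of the ring oxygen.

Step 12
Reactants: 18 methyl (S)-3-hydroxy-2-methylpropanoate
Product: 19 methyl (S)-3-(benzyloxy)-2-methylpropanoate
Conditions: benzyl 2,2,2-trichloroacetimidate, TfOH (cat.), cyclohexane/CH2Cl2, rt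
Reagents that add atoms: benzyl 2,2,2-trichloroacetimidate N=C(OCc1ccccc1)C(Cl)(Cl)Cl
Why: Acid-catalysed O-benzylation avoids base, so the α-stereocentre (future C23) is not epimerised.

Step 13
Reactants: 19 methyl (S)-3-(benzyloxy)-2-methylpropanoate
Product: 20 (S)-3-(benzyloxy)-2-methylpropanal
Conditions: i-Bu2AlH, CH2Cl2, −78 °C
Reagents that add atoms: none
Why: Partial reduction of the ester through the aluminium hemiacetal, stable at −78 °C, gives the aldehyde without epimerisation.

Step 14
Reactants: 20 (S)-3-(benzyloxy)-2-methylpropanal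
Product: 21 (2S,3R)-1-(benzyloxy)-2-methylhex-5-en-3-ol
Conditions: allyltributylstannane, MgBr2·OEt2, CH2Cl2, −78 to −20 °C
Reagents that add atoms: allyltributylstannane C=CC[Sn](CCCC)(CCCC)CCCC
Why: Chelation-controlled allylation: magnesium bridges the aldehyde and benzyloxy oxygens and the stannane attacks the six-membered chelate anti to the α-methyl group, which gives the 22,23-anti alcohol.

Step 15
Reactants: 17 2-{(2R,3S,5R,6S)-6-[(2R)-3-(tert-butyldiphenylsilyloxy)-2-methylpropyl]-5-hydroxy-3,5-dimethyloxan-2-yl}acetaldehyde; 21 (2S,3R)-1-(benzyloxy)-2-methylhex-5-en-3-ol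
Product: 23 bis-oxane alcohol (ring A joined through C17H2 to ring B; 20-OH, 13-OH, 9-OTBDPS, 24-OBn; 10R,12S,13R,15S,16R,18S,20S,22R,23S), via C20 trifluoroacetate 22 (not isolated)
Conditions: TFA/CH2Cl2 1:4, 0 °C to rt; then K2CO3, MeOH, rt
Reagents that add atoms: trifluoroacetic acid OC(=O)C(F)(F)F
Why: Prins cyclisation: 17 and 21 condense to an E oxocarbenium ion that cyclises through a chair with both flanking groups equatorial, and trifluoroacetate traps the C20 cation equatorially, so C18 and C20 are set all-cis to C22; methanolysis then frees the C20 hydroxyl, whose oxygen comes from the acid.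

Step 16
Reactants: 23 bis-oxane alcohol
Product: 24 bis-oxane methyl ether (20-OMe; otherwise as 23)
Conditions: Me3OBF4, 1,8-bis(dimethylamino)naphthalene, CH2Cl2, 0 °C to rt
Reagents that add atoms: trimethyloxonium tetrafluoroborate C[O+](C)C.F[B-](F)(F)F
Why: O-Methylation with Meerwein salt under non-basic conditions; the equatorial secondary hydroxyl reacts far faster than the hindered tertiary C13 hydroxyl.

Step 17
Reactants: 24 bis-oxane methyl ether
Product: 25 C24 primary alcohol (24-OH, 20-OMe, 9-OTBDPS; configuration as 23)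
Conditions: H2 (1 atm), Pd(OH)2/C, EtOAc, rt
Reagents that add atoms: none
Why: Hydrogenolysis of the second benzyl ether, again before any alkene exists.

Step 18
Reactants: 25 C24 primary alcohol
Product: 26 C24 aldehyde (C23 is R by CIP here because CHO outranks C22; spatial arrangement unchanged)
Conditions: Dess–Martin periodinane, NaHCO3, CH2Cl2, 0 °C
Reagents that add atoms: none
Why: Dess–Martin oxidation to the α-methyl aldehyde, used at once so that C23 does not epimerise and the ring-B oxygen does not eliminate.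

Step 19
Reactants: 26 C24 aldehyde
Product: 27 (24E)-enal (C24=C25(CH3)–C26HO)
Conditions: Ph3P=C(CH3)CHO, toluene, 80 °C
Reagents that add atoms: 2-(triphenylphosphoranylidene)propanal CC(C=O)=P(c1ccccc1)(c1ccccc1)c1ccccc1
Why: Wittig reaction with a stabilised ylide gives the E trisubstituted enal under neutral conditions.

Step 20
Reactants: 27 (24E)-enal
Product: 28 (24E,26E)-dienyl iodide (iodine on C27)
Conditions: CrCl2, CHI3, THF/dioxane, 0 °C to rt
Reagents that add atoms: iodoform IC(I)I
Why: Takai olefination converts the aldehyde into the E vinyl iodide; E selectivity is high for conjugated aldehydes and the free tertiary alcohol is tolerated.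

Step 21
Reactants: 28 (24E,26E)-dienyl iodide
Product: 29 (24E,26E,28E)-triene (9-OTBDPS)
Conditions: (E)-prop-1-enylboronic acid, Pd(PPh3)4 (5 mol %), K3PO4 (aq), THF, rt
Reagents that add atoms: (E)-prop-1-enylboronic acid C/C=C/B(O)O
Why: Suzuki–Miyaura coupling with retention at both partners completes the all-E triene after the last acidic step.

Step 22
Reactants: 29 (24E,26E,28E)-triene
Product: 30 C9 primary alcohol
Conditions: Bu4NF, THF, rt
Reagents that add atoms: none
Why: Fluoride cleavage of the primary silyl ether; neutral towards triene, methyl ether and tertiary alcohol.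

Step 23
Reactants: 30 C9 primary alcohol
Product: 31 C9 aldehyde
Conditions: Dess–Martin periodinane, NaHCO3, CH2Cl2, 0 °C
Reagents that add atoms: none
Why: Buffered Dess–Martin oxidation to the α-methyl aldehyde, used crude so that C10 keeps its configuration.

Step 24
Reactants: 31 C9 aldehyde
Product: 32 (8E)-vinyl iodide (C8–C30 fragment, iodine on C8)
Conditions: CrCl2, CHI3, THF/dioxane 1:6, 0 °C to rt
Reagents that add atoms: iodoform IC(I)I
Why: Takai olefination gives the E vinyl iodide under non-basic conditions that do not epimerise C10; the dioxane-rich solvent raises E selectivity for the α-branched aldehyde.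

Step 25
Reactants: 33 (2S,4S)-1,2:4,5-diepoxypentane
Product: 34 (2R)-1-[(2S)-oxiran-2-yl]pent-4-en-2-ol
Conditions: 33 (3 equiv), CH2=CHMgBr (1 equiv), CuI (10 mol %), THF, −40 to −20 °C
Reagents that add atoms: vinylmagnesium bromide C=C[Mg]Br
Why: Copper-catalysed SN2 opening of one epoxide at its terminal carbon; the two epoxides are homotopic, so mono-opening with excess 33 gives a single epoxy alcohol in which C4 is fixed and C2 remains masked as the second epoxide.

Step 26
Reactants: 34 (2R)-1-[(2S)-oxiran-2-yl]pent-4-en-2-ol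
Product: 36 (2R)-1-[(2S)-oxiran-2-yl]pent-4-en-2-yl carbamate, via N-trichloroacetyl carbamate 35 (not isolated)
Conditions: Cl3CC(O)NCO, CH2Cl2, 0 °C; then neutral Al2O3, rt
Reagents that add atoms: trichloroacetyl isocyanate O=C=NC(=O)C(Cl)(Cl)Cl
Why: The only free hydroxyl adds to the isocyanate and the N-trichloroacetyl group is hydrolysed on neutral alumina, which leaves the epoxide intact.

Step 27
Reactants: 36 (2R)-1-[(2S)-oxiran-2-yl]pent-4-en-2-yl carbamate
Product: 37 (2R,4Z)-1-[(2S)-oxiran-2-yl]-5-(4,4,5,5-tetramethyl-1,3,2-dioxaborolan-2-yl)hex-4-en-2-yl carbamate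
Conditions: isopropenylboronic acid pinacol ester (4 equiv), second-generation Grubbs catalyst RuCl2(H2IMes)(PCy3)(=CHPh) (10 mol %), CH2Cl2, 40 °C
Reagents that add atoms: isopropenylboronic acid pinacol ester CC(=C)B1OC(C)(C)C(C)(C)O1
Why: Cross-metathesis of the terminal alkene with the 1,1-disubstituted vinylboronate; the trisubstituted alkenylboronate forms with the bulky boronate trans to the chain (Z by CIP), which is the C6=C7 geometry needed, and the ruthenium carbene tolerates epoxide and carbamate.

Step 28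
Reactants: 37 (2R,4Z)-1-[(2S)-oxiran-2-yl]-5-(4,4,5,5-tetramethyl-1,3,2-dioxaborolan-2-yl)hex-4-en-2-yl carbamate
Product: 39 (2S,4R,6Z)-2-hydroxy-1-[(2-methoxyacryloyl)amino]-7-(4,4,5,5-tetramethyl-1,3,2-dioxaborolan-2-yl)oct-6-en-4-yl carbamate, via amino alcohol 38 (not isolated)
Conditions: NH3 (7 M in MeOH), 40 °C, sealed; evaporate; then 2-methoxyacrylic acid, EDC·HCl, HOBt, i-Pr2NEt, DMF, 0 °C to rt
Reagents that add atoms: ammonia N; 2-methoxyacrylic acid C=C(OC)C(O)=O
Why: Ammonia opens the terminal epoxide at C1 (SN2) and carbodiimide coupling then acylates the amine in preference to the C2 hydroxyl; the acid-labile 2-methoxyacrylamide thus meets only the final coupling.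

Step 29
Reactants: 32 (8E)-vinyl iodide; 39 (2S,4R,6Z)-2-hydroxy-1-[(2-methoxyacryloyl)amino]-7-(4,4,5,5-tetramethyl-1,3,2-dioxaborolan-2-yl)oct-6-en-4-yl carbamate
Product: 40 CNP0155183.1 (target)
Conditions: Pd(dppf)Cl2·CH2Cl2 (10 mol %), K3PO4 (aq), THF/DMF, rt, degassed
Reagents that add atoms: none
Why: Suzuki–Miyaura coupling with retention at both alkenes forms C7–C8 and the E,E-diene; aqueous phosphate at room temperature is tolerated by carbamate, amide, enol ether, free hydroxyls and triene, and no protecting group remains to be removed.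

## Compound list

1 | furan | c1ccoc1 | starting material
2 | 2-furyllithium | [Li]c1ccco1 | intermediate (not isolated)
3 | 2-(furan-2-yl)ethanol | OCCc1ccco1 | intermediate
4 | 2-[2-(benzyloxy)ethyl]furan | c1ccc(COCCc2ccco2)cc1 | intermediate
5 | 5-[2-(benzyloxy)ethyl]furan-2-yllithium | [Li]c1ccc(CCOCc2ccccc2)o1 | intermediate (not isolated)
6 | 5-[2-(benzyloxy)ethyl]-N-methoxy-N-methylfuran-2-carboxamide | CON(C)C(=O)c1ccc(CCOCc2ccccc2)o1 | intermediate
7 | (S)-3-bromo-2-methylpropan-1-ol | OC[C@H](C)CBr | starting material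
8 | (S)-(3-bromo-2-methylpropoxy)(tert-butyl)diphenylsilane | CC(C)(C)[Si](c1ccccc1)(c1ccccc1)OC[C@H](C)CBr | intermediate
9 | [(2S)-3-(tert-butyldiphenylsilyloxy)-2-methylpropyl]magnesium bromide | CC(C)(C)[Si](c1ccccc1)(c1ccccc1)OC[C@H](C)C[Mg]Br | intermediate (not isolated)
10 | (3R)-1-{5-[2-(benzyloxy)ethyl]furan-2-yl}-4-(tert-butyldiphenylsilyloxy)-3-methylbutan-1-one | CC(C)(C)[Si](c1ccccc1)(c1ccccc1)OC[C@H](C)CC(=O)c1ccc(CCOCc2ccccc2)o1 | intermediate
11 | (1S,3R)-1-{5-[2-(benzyloxy)ethyl]furan-2-yl}-4-(tert-butyldiphenylsilyloxy)-3-methylbutan-1-ol | CC(C)(C)[Si](c1ccccc1)(c1ccccc1)OC[C@H](C)C[C@H](O)c1ccc(CCOCc2ccccc2)o1 | intermediate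
12 | (2S)-6-[2-(benzyloxy)ethyl]-2-[(2R)-3-(tert-butyldiphenylsilyloxy)-2-methylpropyl]-6-hydroxy-2H-pyran-3(6H)-one (both C6 epimers) | CC(C)(C)[Si](c1ccccc1)(c1ccccc1)OC[C@H](C)C[C@@H]1OC(O)(CCOCc2ccccc2)C=CC1=O | intermediate (not isolated)
13 | (2S,6R)-6-[2-(benzyloxy)ethyl]-2-[(2R)-3-(tert-butyldiphenylsilyloxy)-2-methylpropyl]-2H-pyran-3(6H)-one | CC(C)(C)[Si](c1ccccc1)(c1ccccc1)OC[C@H](C)C[C@@H]1O[C@H](CCOCc2ccccc2)C=CC1=O | intermediate
14 | (2S,5S,6R)-6-[2-(benzyloxy)ethyl]-2-[(2R)-3-(tert-butyldiphenylsilyloxy)-2-methylpropyl]-5-methyloxan-3-one | CC(C)(C)[Si](c1ccccc1)(c1ccccc1)OC[C@H](C)C[C@@H]1O[C@H](CCOCc2ccccc2)[C@@H](C)CC1=O | intermediate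
15 | (2S,3R,5S,6R)-6-[2-(benzyloxy)ethyl]-2-[(2R)-3-(tert-butyldiphenylsilyloxy)-2-methylpropyl]-3,5-dimethyloxan-3-ol | CC(C)(C)[Si](c1ccccc1)(c1ccccc1)OC[C@H](C)C[C@@H]1O[C@H](CCOCc2ccccc2)[C@@H](C)C[C@@]1(C)O | intermediate
16 | (2S,3R,5S,6R)-2-[(2R)-3-(tert-butyldiphenylsilyloxy)-2-methylpropyl]-6-(2-hydroxyethyl)-3,5-dimethyloxan-3-ol | CC(C)(C)[Si](c1ccccc1)(c1ccccc1)OC[C@H](C)C[C@@H]1O[C@H](CCO)[C@@H](C)C[C@@]1(C)O | intermediate
17 | 2-{(2R,3S,5R,6S)-6-[(2R)-3-(tert-butyldiphenylsilyloxy)-2-methylpropyl]-5-hydroxy-3,5-dimethyloxan-2-yl}acetaldehyde | CC(C)(C)[Si](c1ccccc1)(c1ccccc1)OC[C@H](C)C[C@@H]1O[C@H](CC=O)[C@@H](C)C[C@@]1(C)O | intermediate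
18 | methyl (S)-3-hydroxy-2-methylpropanoate | COC(=O)[C@@H](C)CO | starting material
19 | methyl (S)-3-(benzyloxy)-2-methylpropanoate | COC(=O)[C@@H](C)COCc1ccccc1 | intermediate
20 | (S)-3-(benzyloxy)-2-methylpropanal | O=C[C@@H](C)COCc1ccccc1 | intermediate
21 | (2S,3R)-1-(benzyloxy)-2-methylhex-5-en-3-ol | C=CC[C@H]([C@@H](C)COCc1ccccc1)O | intermediate
22 | C20 trifluoroacetate of 23 | CC(C)(C)[Si](c1ccccc1)(c1ccccc1)OC[C@H](C)C[C@@H]1O[C@H](C[C@@H]2C[C@H](OC(=O)C(F)(F)F)C[C@H]([C@@H](C)COCc3ccccc3)O2)[C@@H](C)C[C@@]1(C)O | intermediate (not isolated)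
23 | bis-oxane alcohol (20-OH, 13-OH, 9-OTBDPS, 24-OBn; 10R,12S,13R,15S,16R,18S,20S,22R,23S) | CC(C)(C)[Si](c1ccccc1)(c1ccccc1)OC[C@H](C)C[C@@H]1O[C@H](C[C@@H]2C[C@H](O)C[C@H]([C@@H](C)COCc3ccccc3)O2)[C@@H](C)C[C@@]1(C)O | intermediate
24 | bis-oxane methyl ether (20-OMe; otherwise as 23) | CC(C)(C)[Si](c1ccccc1)(c1ccccc1)OC[C@H](C)C[C@@H]1O[C@H](C[C@@H]2C[C@H](OC)C[C@H]([C@@H](C)COCc3ccccc3)O2)[C@@H](C)C[C@@]1(C)O | intermediate
25 | C24 primary alcohol (24-OH, 20-OMe, 9-OTBDPS) | CC(C)(C)[Si](c1ccccc1)(c1ccccc1)OC[C@H](C)C[C@@H]1O[C@H](C[C@@H]2C[C@H](OC)C[C@H]([C@@H](C)CO)O2)[C@@H](C)C[C@@]1(C)O | intermediate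
26 | C24 aldehyde (C23 R by CIP, spatially as in 40) | CC(C)(C)[Si](c1ccccc1)(c1ccccc1)OC[C@H](C)C[C@@H]1O[C@H](C[C@@H]2C[C@H](OC)C[C@H]([C@@H](C)C=O)O2)[C@@H](C)C[C@@]1(C)O | intermediate
27 | (24E)-enal | CC(C)(C)[Si](c1ccccc1)(c1ccccc1)OC[C@H](C)C[C@@H]1O[C@H](C[C@@H]2C[C@H](OC)C[C@H]([C@@H](C)/C=C(C)/C=O)O2)[C@@H](C)C[C@@]1(C)O | intermediate
28 | (24E,26E)-dienyl iodide | CC(C)(C)[Si](c1ccccc1)(c1ccccc1)OC[C@H](C)C[C@@H]1O[C@H](C[C@@H]2C[C@H](OC)C[C@H]([C@@H](C)/C=C(C)/C=C/I)O2)[C@@H](C)C[C@@]1(C)O | intermediate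
29 | (24E,26E,28E)-triene, 9-OTBDPS | CC(C)(C)[Si](c1ccccc1)(c1ccccc1)OC[C@H](C)C[C@@H]1O[C@H](C[C@@H]2C[C@H](OC)C[C@H]([C@@H](C)/C=C(C)/C=C/C=C/C)O2)[C@@H](C)C[C@@]1(C)O | intermediate
30 | C9 primary alcohol | OC[C@H](C)C[C@@H]1O[C@H](C[C@@H]2C[C@H](OC)C[C@H]([C@@H](C)/C=C(C)/C=C/C=C/C)O2)[C@@H](C)C[C@@]1(C)O | intermediate
31 | C9 aldehyde | O=C[C@H](C)C[C@@H]1O[C@H](C[C@@H]2C[C@H](OC)C[C@H]([C@@H](C)/C=C(C)/C=C/C=C/C)O2)[C@@H](C)C[C@@]1(C)O | intermediate
32 | (8E)-vinyl iodide, C8–C30 fragment | I/C=C/[C@H](C)C[C@@H]1O[C@H](C[C@@H]2C[C@H](OC)C[C@H]([C@@H](C)/C=C(C)/C=C/C=C/C)O2)[C@@H](C)C[C@@]1(C)O | intermediate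
33 | (2S,4S)-1,2:4,5-diepoxypentane | C1[C@@H](O1)C[C@H]1CO1 | starting material
34 | (2R)-1-[(2S)-oxiran-2-yl]pent-4-en-2-ol | C1[C@@H](O1)C[C@@H](CC=C)O | intermediate
35 | (2R)-1-[(2S)-oxiran-2-yl]pent-4-en-2-yl (trichloroacetyl)carbamate | C1[C@@H](O1)C[C@@H](CC=C)OC(=O)NC(=O)C(Cl)(Cl)Cl | intermediate (not isolated)
36 | (2R)-1-[(2S)-oxiran-2-yl]pent-4-en-2-yl carbamate | C1[C@@H](O1)C[C@@H](CC=C)OC(N)=O | intermediate
37 | (2R,4Z)-1-[(2S)-oxiran-2-yl]-5-(4,4,5,5-tetramethyl-1,3,2-dioxaborolan-2-yl)hex-4-en-2-yl carbamate | C1[C@@H](O1)C[C@@H](C/C=C(C)/B2OC(C)(C)C(C)(C)O2)OC(N)=O | intermediate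
38 | (2S,4R,6Z)-1-amino-2-hydroxy-7-(4,4,5,5-tetramethyl-1,3,2-dioxaborolan-2-yl)oct-6-en-4-yl carbamate | NC[C@@H](O)C[C@@H](C/C=C(C)/B1OC(C)(C)C(C)(C)O1)OC(N)=O | intermediate (not isolated)
39 | (2S,4R,6Z)-2-hydroxy-1-[(2-methoxyacryloyl)amino]-7-(4,4,5,5-tetramethyl-1,3,2-dioxaborolan-2-yl)oct-6-en-4-yl carbamate | C=C(OC)C(=O)NC[C@@H](O)C[C@@H](C/C=C(C)/B1OC(C)(C)C(C)(C)O1)OC(N)=O | intermediate
40 | CNP0155183.1 (2S,4R,6E,8E,10R,12S,13R,15S,16R,18S,20S,22R,23S,24E,26E,28E in chain numbering) | C=C(OC)C(=O)NC[C@@H](O)C[C@@H](C/C=C(C)/C=C/[C@H](C)C[C@@H]1O[C@H](C[C@@H]2C[C@H](OC)C[C@H]([C@@H](C)/C=C(C)/C=C/C=C/C)O2)[C@@H](C)C[C@@]1(C)O)OC(N)=O | target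

## Step count and risks

Total step count: 29. Longest linear sequence: 21 steps (steps 1–3, 5–11, 15–24 and 29, from furan).

**Step 7 (key step).** The oxocarbenium ion formed from hemiketal 12 is cross-conjugated with the enone. Loss of a C17 proton to an exocyclic dienone may compete with hydride capture, the cis selectivity may fall if the half-chair is distorted, and the silyl ether may be partly lost in TFA. Fallback: set out from hemiketal 12, isolated after the NBS stage. Hydrogenation of its ring alkene (H2, Pd/C poisoned with pyridine so that the benzyl ether stays) would give the saturated hemiketal F1. Reduction with Et3SiH/BF3·OEt2, now through a simple non-conjugated oxocarbenium ion, would give the 2,6-cis oxan-3-one F2. Kinetic enolisation away from the alkoxy-bearing C12 (LiN(i-Pr)2, Me3SiCl, −78 °C) would give silyl enol ether F3, and Saegusa–Ito oxidation (Pd(OAc)2, MeCN) would return to enone 13.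

**Step 9.** Poor facial selectivity (equatorial attack giving the C13 epimer) or enolisation of the α-alkoxy ketone by the Grignard reagent. Fallback: set out from ketone 14 and form the C–C bond with dimethylsulfonium methylide (Me3SI, KN(SiMe3)2, THF, 0 °C). This Corey–Chaykovsky reagent adds irreversibly from the axial side and would give the spiro-epoxide F4 with axial CH2 and equatorial oxygen. LiEt3BH would then open F4 at the CH2 carbon and return to alcohol 15.

**Step 15.** Scrambling of the alcohol partner by 2-oxonia-Cope rearrangement, acid-promoted β-elimination of aldehyde 17, or ionisation of the tertiary C13 alcohol in TFA. Fallback: the oxocarbenium ion would be generated intramolecularly and without protic acid. Set out from aldehyde 17: Pinnick oxidation (NaClO2, NaH2PO4, 2-methylbut-2-ene) would give acid F5, and Yamaguchi esterification with alcohol 21 would give ester F6. Reductive acetylation (i-Bu2AlH, then Ac2O, pyridine, DMAP, −78 °C) would give α-acetoxy ether F7. BF3·OEt2/AcOH at 0 °C would close ring B to the 20-acetate F8, and K2CO3/MeOH would return to alcohol 23.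

**Step 27.** Low conversion of the hindered 1,1-disubstituted boronate, homodimerisation of 36, or incomplete geometric selectivity at C6=C7. Fallback: the geometry would be fixed by syn hydrometalation of an alkyne instead, and the coupling roles exchanged. Set out from diepoxide 33:
- ring-opening silylation (t-BuMe2SiCl, Bu4NCl cat.) would give the chloro silyl ether epoxide F9;
- 1-propynyllithium/BF3·OEt2 would give alkynol F10;
- Cp2Zr(H)Cl (excess, THF, 50 °C) then I2 would give the (E)-2-iodoalkene F11;
- carbamoylation as in step 26 would give carbamate F12;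
- NaN3 in DMF would give azide F13;
- HF·pyridine would give the azido alcohol F14;
- Staudinger reduction (PMe3, THF/H2O) and acylation as in step 28 would give the iodo amide F15.

The core would be used as alkenylboronate F16, made from aldehyde 31 with CrCl2, Cl2CHB(pin) and LiI. F15 and F16 under the conditions of step 29 would return to target 40.

## Further compounds

F1 | step 7 | (2S)-6-[2-(benzyloxy)ethyl]-2-[(2R)-3-(tert-butyldiphenylsilyloxy)-2-methylpropyl]-6-hydroxyoxan-3-one | CC(C)(C)[Si](c1ccccc1)(c1ccccc1)OC[C@H](C)C[C@@H]1OC(O)(CCOCc2ccccc2)CCC1=O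
F2 | step 7 | 2,6-cis-6-[2-(benzyloxy)ethyl]-2-[(2R)-3-(tert-butyldiphenylsilyloxy)-2-methylpropyl]oxan-3-one | CC(C)(C)[Si](c1ccccc1)(c1ccccc1)OC[C@H](C)C[C@@H]1O[C@H](CCOCc2ccccc2)CCC1=O
F3 | step 7 | trimethylsilyl enol ether of F2 (C13=C14) | CC(C)(C)[Si](c1ccccc1)(c1ccccc1)OC[C@H](C)C[C@@H]1O[C@H](CCOCc2ccccc2)CC=C1O[Si](C)(C)C
F4 | step 9 | C13 spiro-epoxide of ring A (axial CH2, equatorial O) | CC(C)(C)[Si](c1ccccc1)(c1ccccc1)OC[C@H](C)C[C@@H]1O[C@H](CCOCc2ccccc2)[C@@H](C)C[C@]13CO3
F5 | step 15 | ring-A acetic acid (C18 carboxylic acid) | CC(C)(C)[Si](c1ccccc1)(c1ccccc1)OC[C@H](C)C[C@@H]1O[C@H](CC(=O)O)[C@@H](C)C[C@@]1(C)O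
F6 | step 15 | ester of F5 with alcohol 21 | CC(C)(C)[Si](c1ccccc1)(c1ccccc1)OC[C@H](C)C[C@@H]1O[C@H](CC(=O)O[C@H](CC=C)[C@@H](C)COCc2ccccc2)[C@@H](C)C[C@@]1(C)O
F7 | step 15 | α-acetoxy ether from F6 (both C18 epimers) | CC(C)(C)[Si](c1ccccc1)(c1ccccc1)OC[C@H](C)C[C@@H]1O[C@H](CC(OC(C)=O)O[C@H](CC=C)[C@@H](C)COCc2ccccc2)[C@@H](C)C[C@@]1(C)O
F8 | step 15 | C20 acetate of 23 | CC(C)(C)[Si](c1ccccc1)(c1ccccc1)OC[C@H](C)C[C@@H]1O[C@H](C[C@@H]2C[C@H](OC(C)=O)C[C@H]([C@@H](C)COCc3ccccc3)O2)[C@@H](C)C[C@@]1(C)O
F9 | step 27 | tert-butyl{[(2S)-1-chloro-3-[(2S)-oxiran-2-yl]propan-2-yl]oxy}dimethylsilane | ClC[C@@H](O[Si](C)(C)C(C)(C)C)C[C@H]1CO1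
F10 | step 27 | 1-chloro-2-(tert-butyldimethylsilyloxy)oct-6-yn-4-ol (C2/C4 as in 40) | ClC[C@@H](O[Si](C)(C)C(C)(C)C)C[C@@H](CC#CC)O
F11 | step 27 | (6E)-1-chloro-7-iodo-2-(tert-butyldimethylsilyloxy)oct-6-en-4-ol | ClC[C@@H](O[Si](C)(C)C(C)(C)C)C[C@@H](C/C=C(C)/I)O
F12 | step 27 | carbamate of F11 | ClC[C@@H](O[Si](C)(C)C(C)(C)C)C[C@@H](C/C=C(C)/I)OC(N)=O
F13 | step 27 | (6E)-1-azido-7-iodo-2-(tert-butyldimethylsilyloxy)oct-6-en-4-yl carbamate | [N-]=[N+]=NC[C@@H](O[Si](C)(C)C(C)(C)C)C[C@@H](C/C=C(C)/I)OC(N)=O
F14 | step 27 | (2S,4R,6E)-1-azido-2-hydroxy-7-iodooct-6-en-4-yl carbamate | [N-]=[N+]=NC[C@@H](O)C[C@@H](C/C=C(C)/I)OC(N)=O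
F15 | step 27 | (2S,4R,6E)-2-hydroxy-7-iodo-1-[(2-methoxyacryloyl)amino]oct-6-en-4-yl carbamate | C=C(OC)C(=O)NC[C@@H](O)C[C@@H](C/C=C(C)/I)OC(N)=O
F16 | step 27 | (8E)-alkenylboronic acid pinacol ester of the C8–C30 fragment | CC1(C)OB(/C=C/[C@H](C)C[C@@H]2O[C@H](C[C@@H]3C[C@H](OC)C[C@H]([C@@H](C)/C=C(C)/C=C/C=C/C)O3)[C@@H](C)C[C@@]2(C)O)OC1(C)C
A1 | alternative 1 | ethyl (2E)-C18–C9 dihydroxy enoate (12-OH, 13-OH, 9-OTBDPS; 10R,12S,13R,15S) | CCOC(=O)/C=C/[C@@H](C)C[C@@](C)(O)[C@@H](O)C[C@@H](C)CO[Si](c1ccccc1)(c1ccccc1)C(C)(C)C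
A2 | alternative 1 | ring-A ethyl ester from oxa-Michael closure of A1 | CC(C)(C)[Si](c1ccccc1)(c1ccccc1)OC[C@H](C)C[C@@H]1O[C@H](CC(=O)OCC)[C@@H](C)C[C@@]1(C)O
A3 | alternative 2 | C12/C13 epoxy alcohol (16-OH, 18-OBn, 9-OTBDPS; C12 inverted relative to 40) | CC(C)(C)[Si](c1ccccc1)(c1ccccc1)OC[C@H](C)C[C@H]1O[C@]1(C)C[C@H](C)[C@H](O)CCOCc1ccccc1
A4 | alternative 3 | dimethyl [(4R,5S)-6-(benzyloxy)-5-methyl-2-oxo-4-(triethylsilyloxy)hexyl]phosphonate | COP(=O)(OC)CC(=O)C[C@@H](O[Si](CC)(CC)CC)[C@@H](C)COCc1ccccc1
A5 | alternative 3 | ring-B oxan-4-one (C20 ketone analogue of 23) | CC(C)(C)[Si](c1ccccc1)(c1ccccc1)OC[C@H](C)C[C@@H]1O[C@H](C[C@@H]2CC(=O)C[C@H]([C@@H](C)COCc3ccccc3)O2)[C@@H](C)C[C@@]1(C)O
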